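Numbering used throughout (daucane): ring A = C1, C2, C3, C4, C5. Ring B = C1, C5, C6, C7, C8, C9, C10. C15 is the methyl on C1 and C14 is the methyl on C8.

## Structural features

1. The target is a daucane. Cyclopentane ring A is fused along the C1–C5 bond to cycloheptenone ring B, and O6 carries a vanilloyl group.
2. C1 is quaternary (C15, C2, C5, C10) and lies between the C10 ketone and the ring fusion. C4 is a tertiary carbinol bearing the isopropyl group, C6 is the acyloxy methine, and C10(=O)–C9H=C8(CH3)–C7H2 is a β-methyl enone.
3. The four stereocentres are contiguous around the hub C5, which is bonded to C1, C4 and C6. The fusion is trans. C15, the 4-OH and the 6-O-acyl group share the β face, while H5, H6 and the isopropyl group lie on the α face (1S,4R,5S,6R).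
4. The fragile groups are the δ-acyloxy enone (C7 deprotonation expels the vanillate), the tertiary alcohol (dehydration, or retro-aldol once C6 is a ketone) and the free phenol.
5. The real difficulty is the quaternary C1 inside a seven-membered ring, trans to H5 and cis to the 4-OH two atoms away. Additions to a ring alkene C1=C5 can only give a cis fusion.
6. In ring B the alkene C8=C9 and the functionalised pair C5–C6 are separated by the single methylene C7 and are joined on the other side by the C10–C1 bond.
7. This is the pattern of a cyclohepta-1,4-diene, the retron of the divinylcyclopropane rearrangement with a C6–C7–C8 cyclopropane.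
8. The key step exploits this pattern. It makes C1–C10, closes ring B and sets C1 in one pericyclic event.

## Logic of the disconnections

**17 to 15.** The phenolic O–acetyl bond and the C10=O bond are removed, through 16. The enone is the source of base sensitivity and would interfere with organometallic and radical steps, so it comes last. This leaves an isolated trisubstituted alkene. The forward step must oxidise C10–H in preference to C7–H and C14–H.

**15 to 12 and 13.** The ester C–O bond at O6 is cut. This separates the arene from the terpene core and makes the route convergent at a late stage. The forward step must acylate a hindered secondary alcohol next to a free tertiary one.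

**12 to 10.** The C5–H and C6–O bonds are removed, through 11, to reveal the C5=C6 alkene. Two stereocentres are traded for one alkene next to the 4-OH, which can direct oxygen to the β face. The forward steps need anti addition of O (β, at C6) and H (α, at C5), with hydrogen going to the more substituted carbon.

**10 to 9 (key).** The C1–C10 bond is cut, the C6–C8 bond is re-formed, and the alkenes move back to C1=C5 and C9=C10. Ring B, the quaternary centre and the position of the C8=C9 alkene all collapse into a three-membered ring attached to an intact ring A. In one sentence, the route is the thermal [3,3] rearrangement of the cis-dialkenylcyclopropane 9 into the hydroazulene 10. That sentence does not fit a ring-closing plan on a finished cyclopentane. The forward step needs a cis cyclopropane of defined absolute configuration and must tolerate a fully substituted alkene terminus.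

**9 to 7.** The C9=C10 alkene is cut, through 8, back to a primary alcohol. The second alkenyl group is introduced only when the rearrangement is wanted. The forward steps need a mild oxidation beside an acid-sensitive tertiary allylic alcohol, followed by a methylenation.

**7 to 6.** The C4–isopropyl bond is cut. C4 is set while the cyclopropane is still present, because its quaternary carbon C8 blocks one face of the ketone. After the rearrangement the two faces of ring A differ only as CH3 versus CH2. The forward step needs clean 1,2-addition of a branched nucleophile to a hindered enone.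

**6 to 5.** The C6–C7 and C7–C8 bonds are cut, removing one methylene. This is the only step in which absolute configuration is introduced. The forward step needs a reagent-controlled, stereospecific methylene transfer to a Z allylic alcohol.

**5 to 3 and 4.** The C5–C6 bond between two sp2 carbons is cut. This splits the carbon skeleton into a C6 ring piece and a C4 chain. The forward step needs retention of the Z geometry.

**3 to 1.** The C8–C14 and C6–Sn bonds are cut. Both are made in one carbometalation of a three-carbon alkyne. The forward step needs anti addition so that tin ends up cis to CH2OH.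

## Other disconnections considered

**Alternative 1:** this is the first that comes to mind.
- *Cut and key step:* cut C8=C9. Ring-closing metathesis of the diene A1 with the second-generation Grubbs catalyst would give 12, followed by the same endgame.
- *Stereochemistry:* the metathesis solves only the ring size. The trans-1,2-disubstituted cyclopentane A1 already holds all four stereocentres, including the quaternary C1 and its cis relationship to the 4-OH. These would have to be built one by one without any help from the key step.
- *Ring closure and economy:* the closure joins a 1,1-disubstituted alkene to an allyl group on a neopentyl carbon, which is a slow combination. The chosen plan makes the ring and C1 together and is shorter up to 12.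

**Alternative 2:**
- *Cut and key step:* cut C1–C10 and C5–C6 together. A [2+2] photocycloaddition of the enone A2 with the enediol bis-silyl ether A3 gives the 5-4-5 tricycle A4. Glycol fission of the strained C6–C10 bond then follows.
- *C4 configuration:* both oxygens of ring B arrive correctly placed, but the tricycle forces C10 and C6 to be cis on ring A. A nucleophile can then reach C4 only from the convex face, which places the isopropyl group cis to C15. This is the wrong C4 configuration.
- *Later problems:* after fission C5 lies between two carbonyl groups next to the future carbinol, so epimerisation to the trans fusion competes with elimination. The C8=C9 bond still has to be introduced regioselectively.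
- *Absolute configuration:* the first stereocentres arise in an uncatalysed excited-state reaction, so there is no handle for it.

**Alternative 3:**
- *Cut and key step:* cut the ring-fusion bond C1–C5. In the forward sense the C10 enolate opens the 4,5-epoxide A6 transannularly. A6 is made from the cyclodecadienone A5, which an anionic oxy-Cope ring expansion of a six-membered carbinol would supply.
- *Attraction:* connectivity and oxidation pattern fit exactly, since a γ-hydroxy ketone is formed from an enolate and an epoxide.
- *C4/C5 relationship:* backside opening at C5 gives the 4-OH trans to H5 only if C3 and C6 are cis on the C4=C5 alkene. The chair transition state of the oxy-Cope step, with the ring bond equatorial, delivers them trans. This leads to the 4-OH cis to H5.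
- *C1 and handling:* C1 would depend on the enolate geometry in a flexible ten-membered ring, and the medium ring adds handling problems.

Key step: step 6

Assumption: the stereodescriptors are read literally from the SMILES string. They are (1S,4R,5S,6R) in daucane numbering, which equals (3R,3aS,4R,8aS) in azulene numbering.
Assumption: 1, 4 and 13 are taken as catalogue compounds.

## Steps

Step 1
Reactants: 1 prop-2-yn-1-ol
Product: 3 (2Z)-2-methyl-3-(tributylstannyl)prop-2-en-1-ol, via cyclic alkenylmagnesium alkoxide 2 (not isolated)
Conditions: MeMgBr (2.5 equiv), CuI (10 mol %), THF, −10 °C to rt; then Bu3SnCl, 0 °C to rt; aqueous work-up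
Reagents that add atoms: methylmagnesium bromide, C[Mg]Br; tributyltin chloride, CCCC[Sn](Cl)(CCCC)CCCC
Why: Copper-catalysed anti-carbomagnesiation of the propargylic magnesium alkoxide puts methyl on the internal carbon and magnesium on the terminal carbon inside the five-membered chelate 2, and stereoretentive stannylation then leaves tin cis to CH2OH. This Z geometry is what later becomes the cis relationship on the cyclopropane.

Step 2
Reactants: 3 (2Z)-2-methyl-3-(tributylstannyl)prop-2-en-1-ol; 4 2-bromo-3-methylcyclopent-2-en-1-one
Product: 5 2-[(1Z)-3-hydroxy-2-methylprop-1-en-1-yl]-3-methylcyclopent-2-en-1-one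
Conditions: Pd(PPh3)4 (5 mol %), CuI (10 mol %), CsF (2 equiv), DMF, 45 °C
Reagents that add atoms: none
Why: Stille coupling of an α-halo enone with an alkenylstannane forms C5–C6 with retention of the alkene geometry. Fluoride and copper speed up transmetalation at the hindered partners, and the free hydroxyl group is tolerated.

Step 3
Reactants: 5 2-[(1Z)-3-hydroxy-2-methylprop-1-en-1-yl]-3-methylcyclopent-2-en-1-one
Product: 6 2-[(1R,2S)-2-(hydroxymethyl)-2-methylcyclopropyl]-3-methylcyclopent-2-en-1-one
Conditions: Et2Zn, CH2I2, DME, (4R,5R)-2-butyl-N,N,N′,N′-tetramethyl-1,3,2-dioxaborolane-4,5-dicarboxamide (1.2 equiv), CH2Cl2, −10 °C to rt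
Reagents that add atoms: diiodomethane, ICI
Why: Asymmetric Simmons–Smith cyclopropanation of an allylic alcohol under a stoichiometric chiral dioxaborolane (Charette variant), in which the zinc alkoxide steers the carbenoid to the C6=C8 alkene while the tetrasubstituted, electron-poor enone alkene stays inert. Methylene transfer is stereospecific, so the Z alkene gives the cis cyclopropane, and the facial sense that the (4R,5R) controller imposes on allylic alcohols of every substitution pattern corresponds to C6 (R) and C8 (S).

Step 4
Reactants: 6 2-[(1R,2S)-2-(hydroxymethyl)-2-methylcyclopropyl]-3-methylcyclopent-2-en-1-one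
Product: 7 (1R)-2-[(1R,2S)-2-(hydroxymethyl)-2-methylcyclopropyl]-3-methyl-1-(propan-2-yl)cyclopent-2-en-1-ol
Conditions: iPrMgCl, anhydrous CeCl3 (3.5 equiv each), THF, −78 °C
Reagents that add atoms: isopropylmagnesium chloride, CC(C)[Mg]Cl
Why: Organocerium 1,2-addition to a fully substituted enone, where conjugate addition is blocked at the disubstituted carbon C1 and CeCl3 holds back enolisation and β-hydride reduction. Allylic 1,3-strain with C15 keeps H6 in the plane of ring A, so C7 and C8 flank the carbonyl group on opposite faces. The face under the quaternary C8, which carries C14 and the metal alkoxide arm, is closed, so the nucleophile enters past the C7 methylene and C4 should form as R, with the isopropyl group on the face that C10 will occupy later.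

Step 5
Reactants: 7 (1R)-2-[(1R,2S)-2-(hydroxymethyl)-2-methylcyclopropyl]-3-methyl-1-(propan-2-yl)cyclopent-2-en-1-ol
Product: 8 (1S,2S)-2-[(5R)-5-hydroxy-2-methyl-5-(propan-2-yl)cyclopent-1-en-1-yl]-1-methylcyclopropane-1-carbaldehyde
Conditions: SO3·pyridine, DMSO, Et3N, CH2Cl2, 0 °C
Reagents that add atoms: none
Why: Parikh–Doering oxidation works under basic conditions, which spare the ionisable tertiary allylic alcohol, and it touches only the primary alcohol. The aldehyde has no α-hydrogen, so the cyclopropane stereocentres cannot epimerise.

Step 6
Reactants: 8 (1S,2S)-2-[(5R)-5-hydroxy-2-methyl-5-(propan-2-yl)cyclopent-1-en-1-yl]-1-methylcyclopropane-1-carbaldehyde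
Product: 10 (3R,8aR)-6,8a-dimethyl-3-(propan-2-yl)-1,2,3,5,8,8a-hexahydroazulen-3-ol, via cis-divinylcyclopropane 9 (not isolated)
Conditions: Ph3PCH3Br, KN(SiMe3)2 (2.5 equiv each), THF, −78 to 0 °C; aqueous work-up; then toluene, BHT (cat.), 110 °C
Reagents that add atoms: methyltriphenylphosphonium bromide, C[P+](c1ccccc1)(c1ccccc1)c1ccccc1.[Br-]
Why: Wittig methylenation of the non-enolisable aldehyde completes the cis-1,2-dialkenylcyclopropane 9, which on heating undergoes the concerted, suprafacial [3,3] divinylcyclopropane–cycloheptadiene (Cope) rearrangement: C6–C8 breaks, C1–C10 forms, and the π bonds move to C5=C6 and C8=C9. The only transition state that can give two cis ring alkenes is the endo boat, with both alkenyl groups folded over the C7 methylene, and release of the cyclopropane strain (about 27 kcal/mol) makes the step irreversible. Ring B is closed by a sigmatropic three-to-seven ring expansion rather than an end-to-end cyclisation, so no chain has to be folded, and ring A is carried through unchanged. C1 is the only new stereocentre: in the boat C10 can reach C1 only from the face of ring A over which C8 is held, so the configuration of C6 and C8 (both lost in the step) is handed on to C1, and the (6R,8R) cyclopropane of 9 places C10 on the α face and C15 on the β face, cis to the 4-OH. The step needs the two alkenyl groups to be cis, which the Z alkene of 5 and the stereospecific methylene transfer secure, and it needs no retro-ene escape, which is absent because the only alkyl group on the three-membered ring (C14) is trans to the cyclopentenyl group. The price is steric, since C15 is the inward substituent on the C1 terminus and the reactive rotamer gives up the allylic 1,3-strain minimum, so heating is expected where the parent system rearranges near room temperature. The closest known reaction type is this same rearrangement onto fully substituted alkene termini, an established way to all-carbon quaternary centres in seven-membered rings.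

Step 7
Reactants: 10 (3R,8aR)-6,8a-dimethyl-3-(propan-2-yl)-1,2,3,5,8,8a-hexahydroazulen-3-ol
Product: 11 (3R,3aS,4R,8aR)-3a,4-epoxy-6,8a-dimethyl-3-(propan-2-yl)-1,2,3,3a,4,5,8,8a-octahydroazulen-3-ol
Conditions: VO(acac)2 (2 mol %), t-BuOOH (in decane), CH2Cl2, 0 °C
Reagents that add atoms: tert-butyl hydroperoxide, CC(C)(C)OO
Why: Vanadium-catalysed hydroxyl-directed epoxidation, in which the vanadate ester of the 4-OH (O–C4–C5=C6 dihedral angle near 60°) delivers oxygen to the β face of C5=C6 only. The remote C8=C9 alkene has no directing group and should stay untouched.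

Step 8
Reactants: 11 (3R,3aS,4R,8aR)-3a,4-epoxy-6,8a-dimethyl-3-(propan-2-yl)-1,2,3,3a,4,5,8,8a-octahydroazulen-3-ol
Product: 12 (3R,3aS,4R,8aR)-6,8a-dimethyl-3-(propan-2-yl)-1,2,3,3a,4,5,8,8a-octahydroazulene-3,4-diol
Conditions: Cp2TiCl2 (2.5 equiv), Mn dust, H2O (20 equiv), THF, rt
Reagents that add atoms: none
Why: Titanocene-mediated reductive epoxide opening, in which Cp2TiCl (trivalent titanium) cleaves C5–O homolytically because this gives the tertiary radical, while C6–O is not touched and keeps its β configuration; the aqua complex of Cp2TiCl then transfers a hydrogen atom to C5. The β face of the radical is screened by C15 and by the titanium alkoxides on O4 and O6, so hydrogen should arrive from the α face and give the trans fusion.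

Step 9
Reactants: 12 (3R,3aS,4R,8aR)-6,8a-dimethyl-3-(propan-2-yl)-1,2,3,3a,4,5,8,8a-octahydroazulene-3,4-diol; 13 4-(acetyloxy)-3-methoxybenzoic acid
Product: 15 (3R,3aS,4R,8aR)-3-hydroxy-6,8a-dimethyl-3-(propan-2-yl)-1,2,3,3a,4,5,8,8a-octahydroazulen-4-yl 4-(acetyloxy)-3-methoxybenzoate, via mixed anhydride 14 (not isolated)
Conditions: 13, 2,4,6-trichlorobenzoyl chloride, Et3N, toluene, rt; then 12, DMAP, 40 °C
Reagents that add atoms: 2,4,6-trichlorobenzoyl chloride, O=C(Cl)c1c(Cl)cc(Cl)cc1Cl (its acyl group is found in 14 only)
Why: Yamaguchi esterification is suited to hindered secondary alcohols, and the tertiary 4-OH is too crowded to compete. The C6–O bond is not broken, so the configuration is kept, and the acetate masks the phenol.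

Step 10
Reactants: 15 (3R,3aS,4R,8aR)-3-hydroxy-6,8a-dimethyl-3-(propan-2-yl)-1,2,3,3a,4,5,8,8a-octahydroazulen-4-yl 4-(acetyloxy)-3-methoxybenzoate
Product: 16 (3R,3aS,4R,8aS)-3-hydroxy-6,8a-dimethyl-8-oxo-3-(propan-2-yl)-1,2,3,3a,4,5,8,8a-octahydroazulen-4-yl 4-(acetyloxy)-3-methoxybenzoate
Conditions: Rh2(cap)4 (dirhodium tetrakis(caprolactamate), 1 mol %), t-BuOOH (70% in water, 5 equiv), 1,2-dichloroethane, 40 °C
Reagents that add atoms: tert-butyl hydroperoxide, CC(C)(C)OO
Why: Allylic C–H oxidation by tert-butylperoxyl radicals. C10 hangs on the CH end of the trisubstituted alkene and leads to the β,β-disubstituted enone, C7 is deactivated by the neighbouring acyloxy group, and C14 is primary. No stereocentre is touched.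

Step 11
Reactants: 16 (3R,3aS,4R,8aS)-3-hydroxy-6,8a-dimethyl-8-oxo-3-(propan-2-yl)-1,2,3,3a,4,5,8,8a-octahydroazulen-4-yl 4-(acetyloxy)-3-methoxybenzoate
Product: 17 (3R,3aS,4R,8aS)-3-hydroxy-6,8a-dimethyl-8-oxo-3-(propan-2-yl)-1,2,3,3a,4,5,8,8a-octahydroazulen-4-yl 4-hydroxy-3-methoxybenzoate (target)
Conditions: K2CO3 (0.2 equiv), MeOH, 0 °C
Reagents that add atoms: none
Why: Transesterification of the phenyl acetate, which is far more electrophilic than the hindered secondary benzoate. Catalytic base, low temperature and short contact should keep the vinylogous β-elimination of the vanillate from starting.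

## Compound list

1 | prop-2-yn-1-ol | C#CCO | starting material
2 | 4-methyl-2,5-dihydro-1,2-oxamagnesole (cyclic alkenylmagnesium alkoxide) | CC1=C[Mg]OC1 | intermediate
3 | (2Z)-2-methyl-3-(tributylstannyl)prop-2-en-1-ol | CCCC[Sn](CCCC)(CCCC)/C=C(/C)CO | intermediate
4 | 2-bromo-3-methylcyclopent-2-en-1-one | CC1=C(Br)C(=O)CC1 | starting material
5 | 2-[(1Z)-3-hydroxy-2-methylprop-1-en-1-yl]-3-methylcyclopent-2-en-1-one | CC1=C(/C=C(/C)CO)C(=O)CC1 | intermediate
6 | 2-[(1R,2S)-2-(hydroxymethyl)-2-methylcyclopropyl]-3-methylcyclopent-2-en-1-one | CC1=C(C(=O)CC1)[C@@H]1C[C@]1(C)CO | intermediate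
7 | (1R)-2-[(1R,2S)-2-(hydroxymethyl)-2-methylcyclopropyl]-3-methyl-1-(propan-2-yl)cyclopent-2-en-1-ol | CC1=C([C@@H]2C[C@]2(C)CO)[C@](O)(C(C)C)CC1 | intermediate
8 | (1S,2S)-2-[(5R)-5-hydroxy-2-methyl-5-(propan-2-yl)cyclopent-1-en-1-yl]-1-methylcyclopropane-1-carbaldehyde | CC1=C([C@@H]2C[C@]2(C)C=O)[C@](O)(C(C)C)CC1 | intermediate
9 | (1R)-2-[(1R,2R)-2-ethenyl-2-methylcyclopropyl]-3-methyl-1-(propan-2-yl)cyclopent-2-en-1-ol | CC1=C([C@@H]2C[C@]2(C)C=C)[C@](O)(C(C)C)CC1 | intermediate
10 | (3R,8aR)-6,8a-dimethyl-3-(propan-2-yl)-1,2,3,5,8,8a-hexahydroazulen-3-ol | C1C=C(C)CC=C2[C@](O)(C(C)C)CC[C@]12C | intermediate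
11 | (3R,3aS,4R,8aR)-3a,4-epoxy-6,8a-dimethyl-3-(propan-2-yl)-1,2,3,3a,4,5,8,8a-octahydroazulen-3-ol | CC1=CC[C@@]2(C)CC[C@@](O)(C(C)C)[C@]23O[C@@H]3C1 | intermediate
12 | (3R,3aS,4R,8aR)-6,8a-dimethyl-3-(propan-2-yl)-1,2,3,3a,4,5,8,8a-octahydroazulene-3,4-diol | O[C@@H]1CC(C)=CC[C@@]2(C)CC[C@@](O)(C(C)C)[C@H]12 | intermediate
13 | 4-(acetyloxy)-3-methoxybenzoic acid | COc1cc(C(=O)O)ccc1OC(C)=O | starting material
14 | 4-(acetyloxy)-3-methoxybenzoic 2,4,6-trichlorobenzoic anhydride | COc1cc(C(=O)OC(=O)c2c(Cl)cc(Cl)cc2Cl)ccc1OC(C)=O | intermediate
15 | (3R,3aS,4R,8aR)-3-hydroxy-6,8a-dimethyl-3-(propan-2-yl)-1,2,3,3a,4,5,8,8a-octahydroazulen-4-yl 4-(acetyloxy)-3-methoxybenzoate | COc1cc(C(=O)O[C@@H]2CC(C)=CC[C@@]3(C)CC[C@@](O)(C(C)C)[C@H]23)ccc1OC(C)=O | intermediate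
16 | (3R,3aS,4R,8aS)-3-hydroxy-6,8a-dimethyl-8-oxo-3-(propan-2-yl)-1,2,3,3a,4,5,8,8a-octahydroazulen-4-yl 4-(acetyloxy)-3-methoxybenzoate | COc1cc(C(=O)O[C@@H]2CC(C)=CC(=O)[C@@]3(C)CC[C@@](O)(C(C)C)[C@H]23)ccc1OC(C)=O | intermediate
17 | (3R,3aS,4R,8aS)-3-hydroxy-6,8a-dimethyl-8-oxo-3-(propan-2-yl)-1,2,3,3a,4,5,8,8a-octahydroazulen-4-yl 4-hydroxy-3-methoxybenzoate | COc1cc(C(=O)O[C@@H]2CC(C)=CC(=O)[C@@]3(C)CC[C@@](O)(C(C)C)[C@H]23)ccc1O | target

## Step count and least certain steps

Total step count: 11. Longest linear sequence: 11 steps, from 1. Compounds 4 and 13 enter as purchased.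

**Step 6 (key step).**
- *Risk:* the rearrangement may be too slow. The reactive endo-boat rotamer must bring the C7 methylene into the plane of C15, against allylic 1,3-strain, and must turn C15 inward over the three-membered ring.
- *Consequence:* if much higher temperatures are needed, homolysis of C6–C8 would cause cis–trans isomerisation of the cyclopropane and loss of chirality transfer. Dehydration of the tertiary allylic alcohol would also begin to compete.
- *Fallback:* it sets out from 8 and comes back at 16, so step 10 falls away. The vinyl group is replaced by a ketene, whose sp terminus removes one steric contact and whose tandem Wolff/Cope rearrangement runs near 45 °C.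
- 8 is silylated (Et3SiOTf, 2,6-lutidine) to the triethylsilyl ether F1 and oxidised (Pinnick: NaClO2, NaH2PO4, 2-methylbut-2-ene) to the acid F2.
- F2 is taken through the acid chloride F3 ((COCl)2) with diazomethane and Et3N to the diazoketone F4.
- AgO2CPh and Et3N in THF at 45 °C trigger the Wolff rearrangement to the ketene F5. This undergoes the Cope rearrangement directly to the silylated dienone F6, which already holds the C10 enone.
- HF·pyridine frees the alcohol F7. The conditions of steps 7, 8 and 9 then give the epoxide F8, the diol F9 and finally 16.

**Step 4.**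
- *Risk:* the branched reagent may enolise the ketone or reduce it by β-hydride transfer. Facial selectivity erodes if the rotamer fixed by allylic 1,3-strain is not the only one that reacts.
- *Fallback:* it sets out from 6 and comes back at 7. It uses a smaller sp2 nucleophile without β-hydrogen and saturates it afterwards. 2-Propenylmagnesium bromide with CeCl3 gives the isopropenyl carbinol F10. Homogeneous hydrogenation with RhCl(PPh3)3 and H2 then reduces only the 1,1-disubstituted alkene, leaving the tetrasubstituted ring alkene and the cyclopropane intact.

**Step 8.**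
- *Risk:* hydrogen atom transfer to the planar C5 radical may show poor facial selectivity, because the isopropyl group also crowds the α face. The radical may be lost by β-hydrogen abstraction at C6. Lewis-acid-induced 1,2-shifts from C4 are also possible.
- *Fallback:* it sets out from 11 and comes back at 12. It sets H5 by mechanism instead of by selectivity.
- A Meinwald rearrangement (InCl3, 10 mol %, THF) moves H6 to C5 on the face opposite to the breaking C5–O bond, that is the α face. This gives the trans-fused β-hydroxy ketone F11.
- A Narasaka–Prasad reduction (Et2BOMe, NaBH4, THF/MeOH, −78 °C) then delivers hydride to the α face of the boron chelate and gives the syn diol.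

**Step 10.**
- *Risk:* hydrogen abstraction may occur at C7 or C14 instead of the neopentyl-like C10. The allyl radical may also be trapped at the tertiary end C8, so that part of the material stops at peroxides or ends as isomeric enones.
- *Fallback:* it sets out from 15 and comes back at 16. It fixes the regiochemistry by ionic steps.
- mCPBA gives the 8,9-epoxide F12 as a mixture of faces, which is of no consequence.
- Phenylselenide (PhSeSePh, NaBH4, EtOH) opens F12 at the secondary carbon C9 to the hydroxy selenide F13.
- Oxidation with H2O2 and syn elimination away from the carbinol carbon give the tertiary allylic alcohol F14.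
- Babler–Dauben oxidative transposition with pyridinium chlorochromate, C5H5NH[CrO3Cl], then moves the oxygen from C8 to C10 and gives the enone.

## Further compounds

F1 | step 6 | O-triethylsilyl derivative of 8 | CC1=C([C@@H]2C[C@]2(C)C=O)[C@](O[Si](CC)(CC)CC)(C(C)C)CC1
F2 | step 6 | cyclopropanecarboxylic acid from F1 | CC1=C([C@@H]2C[C@]2(C)C(=O)O)[C@](O[Si](CC)(CC)CC)(C(C)C)CC1
F3 | step 6 | acid chloride of F2 | CC1=C([C@@H]2C[C@]2(C)C(=O)Cl)[C@](O[Si](CC)(CC)CC)(C(C)C)CC1
F4 | step 6 | diazomethyl ketone from F3 | CC1=C([C@@H]2C[C@]2(C)C(=O)C=[N+]=[N-])[C@](O[Si](CC)(CC)CC)(C(C)C)CC1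
F5 | step 6 | cyclopropylketene from F4 | CC1=C([C@@H]2C[C@]2(C)C=C=O)[C@](O[Si](CC)(CC)CC)(C(C)C)CC1
F6 | step 6 | O-triethylsilyl derivative of the 10-oxo analogue of 10 | O=C1C=C(C)CC=C2[C@](O[Si](CC)(CC)CC)(C(C)C)CC[C@]12C
F7 | step 6 | 10-oxo analogue of 10 | O=C1C=C(C)CC=C2[C@](O)(C(C)C)CC[C@]12C
F8 | step 6 | 10-oxo analogue of 11 | CC1=CC(=O)[C@@]2(C)CC[C@@](O)(C(C)C)[C@]23O[C@@H]3C1
F9 | step 6 | 10-oxo analogue of 12 | O[C@@H]1CC(C)=CC(=O)[C@@]2(C)CC[C@@](O)(C(C)C)[C@H]12
F10 | step 4 | isopropenyl analogue of 7 | CC1=C([C@@H]2C[C@]2(C)CO)[C@](O)(C(C)=C)CC1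
F11 | step 8 | trans-fused 4-hydroxy-6-ketone (6-oxo analogue of 12) | O=C1CC(C)=CC[C@@]2(C)CC[C@@](O)(C(C)C)[C@H]12
F12 | step 10 | 8,9-epoxide of 15 | COc1cc(C(=O)O[C@@H]2CC3(C)OC3C[C@@]3(C)CC[C@@](O)(C(C)C)[C@H]23)ccc1OC(C)=O
F13 | step 10 | 8-hydroxy-9-(phenylselanyl) derivative from F12 | COc1cc(C(=O)O[C@@H]2CC(C)(O)C([Se]c3ccccc3)C[C@@]3(C)CC[C@@](O)(C(C)C)[C@H]23)ccc1OC(C)=O
F14 | step 10 | 8-hydroxy-9-ene (tertiary allylic alcohol) from F13 | COc1cc(C(=O)O[C@@H]2CC(C)(O)C=C[C@@]3(C)CC[C@@](O)(C(C)C)[C@H]23)ccc1OC(C)=O
A1 | alternative 1 | metathesis diene (1-allyl-1-methyl-2-(1-hydroxy-3-methylbut-3-enyl)-3-isopropylcyclopentan-3-ol) | O[C@H](CC(C)=C)[C@H]1[C@](O)(C(C)C)CC[C@]1(C)CC=C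
A2 | alternative 2 | 3-methylcyclopent-2-en-1-one | CC1=CC(=O)CC1
A3 | alternative 2 | 4-methyl-1,2-bis(trimethylsilyloxy)cyclopent-1-ene | CC1CC(O[Si](C)(C)C)=C(O[Si](C)(C)C)C1
A4 | alternative 2 | cis-anti-cis 5-4-5 photoadduct | C[C@]12CCC(=O)[C@H]1[C@]1(O[Si](C)(C)C)CC(C)C[C@]21O[Si](C)(C)C
A5 | alternative 3 | 6-hydroxy-4-isopropyl-1,8-dimethylcyclodeca-4,8-dien-10-one (daucane numbering) | CC1CC/C(C(C)C)=C/[C@H](O)C/C(C)=C\C1=O
A6 | alternative 3 | 4,5-epoxide of A5 | CC1CC[C@@]2(C(C)C)O[C@@H]2[C@H](O)C/C(C)=C\C1=O
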